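At early times E climbs fast in the earlier runs, and the question for a new flask at [D] = 23 mM is how far along that climb its enzyme stands.

| flask | D | X | remark | time |
|---|---|---|---|---|
| green | 23 mM | 2.9 µM | run made earlier |  |
| blue | 23 mM | 4.3 µM | run made earlier |  |
| red | 46 mM | 5.8 µM | run made earlier |  |
| flask | 23 mM | 5.8 µM |  | 15 d |

| run | time / d | E / % |
|---|---|---|
| green | 0.0833 | 56.6 |
| green | 0.208 | 84.1 |
| green | 0.625 | 82.7 |
| green | 1.25 | 81.3 |
| green | 4.00 | 77.8 |
| green | 10.0 | 69.6 |
| blue | 0.0833 | 73.8 |
| blue | 0.208 | 84.7 |
| blue | 0.625 | 82.7 |
| blue | 1.25 | 80.7 |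
| blue | 4.00 | 79.1 |
| blue | 10.0 | 72.6 |
| red | 0.0833 | 60.1 |
| red | 0.250 | 78.4 |
| red | 0.833 | 75.8 |
| red | 3.00 | 71.0 |
| red | 10.0 | 58.1 |

(readings scatter by 1 percentage point)

- the numbers in the tables scatter by 1 percentage point (one standard deviation)

1. time up to 15 d at which E stands highest
2. the amount of E, in percent of the D charged, at that time

In the green run E rose to 84.1% within 0.208 d and then fell by 13 percentage points between 0.625 d and 10.0 d, so the rise ran far faster than the fall, and I took the top as the crossing at which the fast rise gives way to the slow fall. As a working rule at fixed [D], in the manner of Selwyn's test, I measured the rise by the product [X]t.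

My first way was a straight line. The first green reading gives a mean turnover of 53900 /d per X charged, and at that rate the top blue reading, 84.7%, needs [X]t = 0.0312 M·s, which is 0.0623 d in the new flask.

My second way read the top directly from the runs. I took the highest reading at this [D], blue at 0.208 d, as marking the enzyme-time of the top, [X]t at the peak, 0.0773 M·s, which gives 0.154 d in the new flask.

The two parted, and the first blue reading exposed the line: at [X]t = 0.0309 M·s, about where the line had finished, E stood at 73.8%, lower than the top blue reading, so the rate had dropped on the way. The green reading at 0.208 d, with [X]t = 0.0521 M·s, was 84.1%, which is 0.6 points below the top blue reading against a scatter of 1 point, so these two readings did not separate the two values of [X]t, but I kept 0.154 d as an estimate with that margin.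

The forecast, holding that “The peak should come soon after D runs out”, gave 86% at 0.11 d, earlier than my time.

The new flask gave 84.9% at 0.155 d, and D still stood at 11.8% of its charge at that moment.

    D + X ⇌ L (K = 720 /M, k = 50000 /M/min)
    L ⇌ X + E (K = 0.0100 M, k = 51.0 /min)
    2 D → G (k = 0.0210 /M/min)

There [X]t was 0.0777 M·s, beside the 0.0773 M·s read from blue. At half the best time, [X]t in the new flask was 0.0388 M·s and E stood at 80.7%, between the blue reading of 73.8% at 0.0309 M·s and the green reading of 84.1% at 0.0521 M·s.

The data are calculated for substances that don't exist; noise was put on by code.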